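**Assumptions (remarks on the chemistry)**
- Ring numbering used throughout: O1, C2 (3,4-dimethoxyphenyl), C3 (methyl), C4 (methyl), C5 (4-hydroxy-3,5-dimethoxyphenyl). In this numbering the target is (2S,3S,4R,5R): the aryl groups are cis to each other, the methyl groups are cis to each other, and each aryl group is trans to its neighbouring methyl group.
- The facial sense of the aminoindanol-derived triazolium carbene with this aldehyde is to be settled by one calibration run. The route is written for the antipode that gives the 4R lactone; both antipodes of the salt are commercial.
- Catalyst-bound species and carbocations are treated as mechanistic intermediates in the Why lines and carry no compound number.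

## Structural features

The target is a single oxolane ring with four contiguous stereocentres: C2 carries a 3,4-dimethoxyphenyl group, C3 and C4 a methyl group each, and C5 a 4-hydroxy-3,5-dimethoxyphenyl group. The relative configuration is 2,3-trans, 3,4-cis, 4,5-trans, so both aryl groups lie on one face and both methyl groups on the other. With two identical aryl groups this array would be meso; the molecule is chiral only because the aryl groups differ, so absolute control means fixing that the R-configured C4 is the methyl-bearing carbon next to the phenolic ring. Both ring C–O bonds are benzylic and activated by para oxygen donors: acid can ionize them (epimerization, or irreversible Friedel–Crafts closure to an aryltetralin), hydrogenolysis can cleave them, and the free phenol is sensitive to oxidants. The real difficulty is the cis relationship of the C3 and C4 methyl groups, which no equilibration can produce, together with the near-symmetry, which leaves few handles for an enantioselective entry. The aryl-bearing carbons are easier, because each prefers to sit trans to its neighbouring methyl group. The key step exploits the C4–C5 and O1–C2 bonds: C5 is a carbinol carbon that can come from an aryl aldehyde, and C4 with its methyl group is the β-carbon of a four-carbon enal whose carbonyl carbon becomes C2 at the carboxyl oxidation level. This leaves C3 as an enolizable methylene for the second methyl group and C2 as an electrophilic site for the second aryl group.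

## Logic of the disconnections

**13 from 12.** No skeletal bond is removed. The C5–O1 bond of 13 is opened and re-closed in thought, which relates 13 to 12, its epimer at C5. The cut is placed here because C5 of 13 carries a para-hydroxyaryl group and holds it trans to the C4 methyl group, the arrangement favoured at equilibrium. Every earlier step is thereby freed from delivering the 4,5-trans relationship. The forward step must ionize C5–O1 reversibly without letting the cation be trapped by the other aryl ring.

**12 from 11.** The phenolic O–H is exchanged for an O–S bond to a sulfonyl group. The sulfonyl group cancels the donor power of the para oxygen, so in 11 the C5–O1 bond resists ionization and the two benzylic centres become chemically distinct. The forward step must break the S–O bond with base while leaving the ring ether alone.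

**11 from 9 and 10.** The C2–aryl bond is cut, giving 9 as a C2 electrophile at the aldehyde oxidation level and 10 as the arene nucleophile. C2 sits next to O1 and can be ionized to a ring oxocarbenium ion, and the substituents on C3, C4 and C5 of 9 all block the same face, so the arene must arrive trans to the C3 methyl group. One aryl ring and the C2 stereocentre are removed. The forward step needs substitution para to a methoxy group of 10 and must not lose the C3 configuration through the cyclic enol ether.

**9 from 8.** The C2–H bond is exchanged for a carbonyl group. The carboxyl level at C2 is what the annulation delivers and what makes C3 enolizable. The forward reduction must stop at the lactol.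

**8 from 7.** The C–H bonds at C3 and at its methyl carbon are removed, leaving the exocyclic alkene of 7. Hydrogen added to a planar C3 from the face away from the cis C4 methyl and C5 aryl groups puts the new methyl group on their face, which gives the 3,4-cis relationship that enolate alkylation would not. The C3 stereocentre is removed. The forward step needs a catalyst that neither moves the double bond nor cleaves the benzylic C5–O1 bond.

**7 from 4.** The C3=CH2 bond is cut. The C3 methylene of 4 is its only acidic site, and a one-carbon iminium electrophile followed by elimination installs the methylidene group. The forward step needs clean mono-functionalization and a sulfonate that tolerates an amide base.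

**4 from 2 and 3.** The C4–C5 and O1–C2 bonds are cut. 2 supplies C5 with its aryl group, and 3 supplies C2, C3, C4 and the C4 methyl group. Both carbons to be joined are carbonyl-type electrophiles, so the polarity of 3 must be inverted by a carbene catalyst, which then also closes the ring. Ring, two bonds and two stereocentres fall back to two simple aldehydes. The forward step must favour cross- over self-annulation, control the face of C4, and give the cis lactone.

**2 from 1.** The aryl O–S bond is cut. The sulfonate serves three purposes: it makes the aldehyde of 2 more electrophilic than that of 3, it masks the phenol through steps 2 to 6, and it holds C5 configurationally stable until it is removed. 1, 3 and 10 are purchased.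

## Other disconnections considered

**Alternative 1:** The cuts fall on C2–C3 and C4–C5 and, later, on both C–aryl bonds. Furan (A1) and maleic anhydride (A2) would combine in a Diels–Alder reaction to the exo oxabicyclic anhydride A3. Reduction of the anhydride carbons to the two methyl groups and oxidative cleavage of the ring alkene would give the meso diacid A4, whose carboxyl groups would be replaced by the aryl groups in two decarboxylative cross-couplings.
- In favour: the cycloaddition needs no catalyst, is cheap and scalable, and is more dependable than the carbene annulation. On reliability of the key step this plan is the better one.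
- In favour: the exo topology encodes the relative configuration exactly, since in A4 the cis methyl groups lie trans to both carboxyl carbons. On relative stereochemistry it is at least the equal of the chosen plan, which needs a final epimerization.
- Against: A3 and A4 are meso, and the target is chiral only through the difference between its aryl groups. The two enantiotopic carboxyl groups would have to be distinguished by a desymmetrization and then coupled one after the other with different aryl partners.
- Against: the α-oxy radical or organometallic intermediates of such couplings lose the C2 and C5 configuration, and a return to trans would be by preference and not by design.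
- Against: A3 reverts to A1 and A2 on warming, and two carbonyl-to-methyl reductions plus an alkene cleavage are oxidation-state overhead.
- Comparison: the sequence would probably need about half as many steps again as the eight of the chosen route. Mechanistically the chosen plan sets the absolute configuration in the step that builds the ring, whereas this one builds a symmetric ring and must break the symmetry afterwards.

**Alternative 2:** The cut is the C3–C4 bond. In bromo ether A5, O1 already links the two aryl-bearing carbons and C2 carries a vinyl group. Bu3SnH with azobisisobutyronitrile would generate the secondary radical at C4, which should add 5-exo-trig to the inner vinyl carbon; the resulting primary radical becomes the C3 methyl group of A6, the O-benzyl ether of the target.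
- In favour: ring, C3–C4 bond and one methyl group arise in one step, and both aryl groups are in place beforehand, so no cation is ever generated beside an electron-rich arene. On that point it is safer than steps 6 and 8 of the chosen plan.
- In favour: the chair-like transition state usually invoked for 5-hexenyl radicals predicts the C3 and C4 substituents cis to each other and each trans to its flanking aryl group, which is the pattern of the target.
- In favour: the route could be about six steps, so on step count it is the better plan.
- Against: the difficulty moves into A5, an unsymmetrical ether between two secondary benzylic carbons. Bromoetherification of a propenylarene with a chiral allylic alcohol, the obvious assembly, offers no control of C5 with respect to C2.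
- Against: selectivity in acyclic 3-oxahexenyl radical closures is usually moderate, and here C3 and C4 depend on it at once. Stoichiometric tin must be removed late, and hydrogenolysis of the benzyl ether competes with the two benzylic ring C–O bonds.
- Comparison: the chosen route sets each stereocentre in turn on a ring with a clear facial bias and fixes the absolute configuration catalytically. The alternative is shorter but would likely still need an acid equilibration at C5 at the end, so that operation is not saved.

**Alternative 3:** The cuts are O1–C5 and C4–C5. This is the same carbon–carbon bond as in the chosen plan, but C4 is now the nucleophilic carbon of an enol carbamate. BF3·OEt2 would condense the hydroxyl group of the anti homoaldol adduct A7 with aldehyde A8 to an oxocarbenium ion. The enol carbamate carbon would attack it, and loss of the carbamoyl group would leave the C4 carbaldehyde A9.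
- In favour: the plan is convergent, both aryl-bearing carbons enter as aldehydes, and no late arylation is needed.
- In favour: metallated crotyl carbamates with a chiral diamine are a well-established source of anti adducts of high enantiomeric purity. On absolute stereocontrol this alternative is better founded than a carbene annulation with a simple aryl aldehyde.
- Against: C4 emerges as a formyl group, not a methyl group. Reduction, activation and hydride displacement at a hindered centre add three steps.
- Against: the formyl-bearing C4 is epimerizable and must stay cis to the C3 methyl group, the chiral base and the titanium reagent are stoichiometric and cryogenic, and debenzylation again competes with the ring C–O bonds.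
- Comparison: the step count would be about eight or nine, equal to the chosen plan. Structurally the chosen plan brings C4 in with its methyl group at the final oxidation level and makes the cis-dimethyl pair by hydrogenation from the open face, whereas this alternative needs the same relationship to survive as an enolizable aldehyde.

Key step: step 2

## Route

Step 1
Reactants: 1 syringaldehyde (4-hydroxy-3,5-dimethoxybenzaldehyde)
Product: 2 4-formyl-2,6-dimethoxyphenyl 4-methylbenzenesulfonate
Conditions: TsCl (1.2 equiv), K2CO3 (2 equiv), acetone, reflux
Reagents that add atoms: 4-methylbenzenesulfonyl chloride (TsCl), Cc1ccc(cc1)S(Cl)(=O)=O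
Why: O-Sulfonylation of a phenol: the phenoxide attacks sulfur and displaces chloride while the aldehyde is inert to carbonate; the sulfonate turns the para oxygen from a donor into an acceptor, which the next step needs, and masks the phenol until step 7.

Step 2
Reactants: 2 4-formyl-2,6-dimethoxyphenyl 4-methylbenzenesulfonate; 3 (E)-crotonaldehyde ((E)-but-2-enal)
Product: 4 (4R,5S)-5-[3,5-dimethoxy-4-(tosyloxy)phenyl]-4-methyloxolan-2-one (cis lactone)
Conditions: cis-2-mesityl-5a,10b-dihydro-4H,6H-indeno[2,1-b][1,2,4]triazolo[4,3-d][1,4]oxazin-2-ium chloride (10 mol %; whichever antipode gives the 4R lactone), DBU (1,8-diazabicyclo[5.4.0]undec-7-ene, 10 mol %), THF, 4 Å molecular sieves, rt; 3 added slowly to 2 (1.5 equiv)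
Reagents that add atoms: none
Why: The carbene released from the triazolium salt adds to the carbonyl group of 3, and a proton shift gives the conjugated enaminol (extended Breslow intermediate), whose former β-carbon is nucleophilic. That carbon adds to the carbonyl carbon of 2 (C4–C5), the enol tautomerizes to an acyl azolium, and the C5 alkoxide attacks the acyl carbon (O1–C2) in a 5-exo-trig acyl substitution that closes the oxolanone and frees the carbene. The closest known reaction type is the carbene-catalysed homoenolate [3+2] annulation of enals with aryl aldehydes to cis-4,5-disubstituted γ-butyrolactones. C4 is set by the catalyst: the indane wall of the aminoindanol backbone shields one face of the enaminol, so with the chosen enantiomer the aldehyde should meet the β-carbon on the face that leads to 4R. C5 follows from the mutual orientation of the partners in the C–C bond-forming transition state, which in this reaction class places the aryl group and the β-substituent cis on the lactone; any trans isomer is to be removed by chromatography. The step needs cross-annulation to win over self-annulation of 3 and over benzoin coupling: 2 cannot form a homoenolate, its carbonyl group is made more electrophilic than that of 3 by the para sulfonyloxy group, it is kept in excess while 3 is added slowly, and the N-mesityl group steers the carbene toward the enal.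

Step 3
Reactants: 4 (4R,5S)-5-[3,5-dimethoxy-4-(tosyloxy)phenyl]-4-methyloxolan-2-one
Product: 7 (4R,5S)-5-[3,5-dimethoxy-4-(tosyloxy)phenyl]-4-methyl-3-methylideneoxolan-2-one, via Mannich base 5 (not isolated), via trimethylammonium iodide 6 (not isolated)
Conditions: LiN(iPr)2 (1.1 equiv, commercial solution), THF, −78 °C, then CH2=NMe2+ I−, −78 → 0 °C; MeI, MeOH, rt; aq NaHCO3, CH2Cl2, rt
Reagents that add atoms: N,N-dimethylmethylideneammonium iodide (Eschenmoser's salt), C=[N+](C)C.[I-], supplies the exocyclic CH2; iodomethane, CI, adds its methyl group to 6 only, and that group leaves again with trimethylamine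
Why: Eschenmoser methylenation: Mannich reaction of the lithium enolate, N-methylation and base-induced β-elimination of trimethylamine should give the exocyclic enoate; the sulfonate is flanked by two methoxy groups and has no ortho hydrogen for an anionic rearrangement, and C4 and C5 are not acidic and stay as set.

Step 4
Reactants: 7 (4R,5S)-5-[3,5-dimethoxy-4-(tosyloxy)phenyl]-4-methyl-3-methylideneoxolan-2-one
Product: 8 (3S,4R,5S)-5-[3,5-dimethoxy-4-(tosyloxy)phenyl]-3,4-dimethyloxolan-2-one (all-cis lactone)
Conditions: H2 (1–3 atm), RhCl(PPh3)3 (5 mol %), toluene–EtOH, rt
Reagents that add atoms: none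
Why: Homogeneous hydrogenation of a 1,1-disubstituted alkene: the rhodium hydride should reach the exocyclic double bond from the face opposite the cis C4 methyl and C5 aryl groups, so the new C3 methyl group ends up on their face (3S); the soluble catalyst is chosen because it does not hydrogenolyse the benzylic C5–O1 bond or the aryl sulfonate and has little tendency to move the double bond into the ring.

Step 5
Reactants: 8 (3S,4R,5S)-5-[3,5-dimethoxy-4-(tosyloxy)phenyl]-3,4-dimethyloxolan-2-one
Product: 9 (3S,4R,5S)-5-[3,5-dimethoxy-4-(tosyloxy)phenyl]-3,4-dimethyloxolan-2-ol (lactol, both C2 anomers)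
Conditions: iBu2AlH (1.1 equiv), CH2Cl2, −78 °C; aq Rochelle salt
Reagents that add atoms: none
Why: Partial reduction of a lactone: the aluminium hemiacetal is stable at −78 °C and gives the lactol on work-up; the aryl sulfonate is inert to the hydride at this temperature, the medium is not basic so the C3 centre next to the carbonyl group is not epimerized, and the lactol is used promptly.

Step 6
Reactants: 9 (3S,4R,5S)-5-[3,5-dimethoxy-4-(tosyloxy)phenyl]-3,4-dimethyloxolan-2-ol; 10 veratrole (1,2-dimethoxybenzene)
Product: 11 (2S,3S,4R,5S)-2-(3,4-dimethoxyphenyl)-5-[3,5-dimethoxy-4-(tosyloxy)phenyl]-3,4-dimethyloxolane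
Conditions: 10 (3 equiv), BF3·OEt2 (1.5 equiv), CH2Cl2, −78 → −20 °C
Reagents that add atoms: none
Why: Friedel–Crafts arylation of a cyclic oxocarbenium ion: BF3 ionizes the lactol hydroxyl and 10 attacks through its 4-position, para to a methoxy group; the C3 methyl, C4 methyl and C5 aryl groups all cover one face, so the arene should add to the other and give the 2,3-trans product (2S). The sulfonyloxy group keeps the C5 aryl ring too electron-poor to assist C5–O1 ionization or to compete as a nucleophile.

Step 7
Reactants: 11 (2S,3S,4R,5S)-2-(3,4-dimethoxyphenyl)-5-[3,5-dimethoxy-4-(tosyloxy)phenyl]-3,4-dimethyloxolane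
Product: 12 (2S,3S,4R,5S)-2-(3,4-dimethoxyphenyl)-5-(4-hydroxy-3,5-dimethoxyphenyl)-3,4-dimethyloxolane (C5 epimer of the target)
Conditions: KOH, EtOH–H2O, 80 °C; then dil. HCl to pH 6
Reagents that add atoms: none
Why: Alkaline cleavage of an aryl sulfonate: hydroxide attacks sulfur and the phenoxide leaves (S–O fission), while the ring ether and the methyl ethers are inert to base and no stereocentre is acidic.

Step 8
Reactants: 12 (2S,3S,4R,5S)-2-(3,4-dimethoxyphenyl)-5-(4-hydroxy-3,5-dimethoxyphenyl)-3,4-dimethyloxolane
Product: 13 (2S,3S,4R,5R)-2-(3,4-dimethoxyphenyl)-5-(4-hydroxy-3,5-dimethoxyphenyl)-3,4-dimethyloxolane (target)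
Conditions: BF3·OEt2 (0.3 equiv), CH2Cl2, −20 → 0 °C; aq NaHCO3
Reagents that add atoms: none
Why: Acid-catalysed epimerization under thermodynamic control: coordination at O1 allows heterolysis of C5–O1 to a benzylic cation stabilized by the para hydroxyl group (a protonated quinone methide), and 5-exo-trig re-closure by the C2 oxygen should favour the aryl group trans to the C4 methyl group (5R). C2 can ionize in the same way but already holds its favoured trans arrangement, and C3 and C4 have no pathway for change.

## Compound list

1 | syringaldehyde (4-hydroxy-3,5-dimethoxybenzaldehyde) | COc1cc(C=O)cc(OC)c1O | starting material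
2 | 4-formyl-2,6-dimethoxyphenyl 4-methylbenzenesulfonate | Cc1ccc(cc1)S(=O)(=O)Oc1c(OC)cc(C=O)cc1OC | intermediate
3 | (E)-crotonaldehyde | C/C=C/C=O | starting material
4 | (4R,5S)-5-[3,5-dimethoxy-4-(tosyloxy)phenyl]-4-methyloxolan-2-one | Cc1ccc(cc1)S(=O)(=O)Oc1c(OC)cc(cc1OC)[C@H]1OC(=O)C[C@H]1C | intermediate
5 | (3S,4R,5S)-3-[(dimethylamino)methyl]-5-[3,5-dimethoxy-4-(tosyloxy)phenyl]-4-methyloxolan-2-one (Mannich base, 3,4-trans expected) | Cc1ccc(cc1)S(=O)(=O)Oc1c(OC)cc(cc1OC)[C@H]1OC(=O)[C@H](CN(C)C)[C@H]1C | intermediate (not isolated)
6 | [(3S,4R,5S)-5-[3,5-dimethoxy-4-(tosyloxy)phenyl]-4-methyl-2-oxooxolan-3-yl]-N,N,N-trimethylmethanaminium iodide | Cc1ccc(cc1)S(=O)(=O)Oc1c(OC)cc(cc1OC)[C@H]1OC(=O)[C@H](C[N+](C)(C)C)[C@H]1C.[I-] | intermediate (not isolated)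
7 | (4R,5S)-5-[3,5-dimethoxy-4-(tosyloxy)phenyl]-4-methyl-3-methylideneoxolan-2-one | Cc1ccc(cc1)S(=O)(=O)Oc1c(OC)cc(cc1OC)[C@H]1OC(=O)C(=C)[C@H]1C | intermediate
8 | (3S,4R,5S)-5-[3,5-dimethoxy-4-(tosyloxy)phenyl]-3,4-dimethyloxolan-2-one (all-cis) | Cc1ccc(cc1)S(=O)(=O)Oc1c(OC)cc(cc1OC)[C@H]1OC(=O)[C@@H](C)[C@H]1C | intermediate
9 | (3S,4R,5S)-5-[3,5-dimethoxy-4-(tosyloxy)phenyl]-3,4-dimethyloxolan-2-ol (C2 anomers) | Cc1ccc(cc1)S(=O)(=O)Oc1c(OC)cc(cc1OC)[C@H]1OC(O)[C@@H](C)[C@H]1C | intermediate
10 | veratrole (1,2-dimethoxybenzene) | COc1ccccc1OC | starting material
11 | (2S,3S,4R,5S)-2-(3,4-dimethoxyphenyl)-5-[3,5-dimethoxy-4-(tosyloxy)phenyl]-3,4-dimethyloxolane | COc1ccc([C@H]2O[C@H](c3cc(OC)c(OS(=O)(=O)c4ccc(C)cc4)c(OC)c3)[C@H](C)[C@@H]2C)cc1OC | intermediate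
12 | (2S,3S,4R,5S)-2-(3,4-dimethoxyphenyl)-5-(4-hydroxy-3,5-dimethoxyphenyl)-3,4-dimethyloxolane | COc1ccc([C@H]2O[C@H](c3cc(OC)c(O)c(OC)c3)[C@H](C)[C@@H]2C)cc1OC | intermediate
13 | (2S,3S,4R,5R)-2-(3,4-dimethoxyphenyl)-5-(4-hydroxy-3,5-dimethoxyphenyl)-3,4-dimethyloxolane | COc1ccc([C@H]2O[C@@H](c3cc(OC)c(O)c(OC)c3)[C@H](C)[C@@H]2C)cc1OC | target

## Step count and risk

Total step count: 8. Longest linear sequence: 8 steps (1 → 13); 3 and 10 enter as purchased reactants.

The least certain steps, in route order with the key step first:

**Step 2 (key step).** The most likely failure is weak enantiofacial discrimination at the β-carbon, because a simple aryl aldehyde offers the catalyst no second binding point. Self-annulation of 3, benzoin-type coupling of 2, and erosion of the cis preference are further risks. The fallback makes the same two stereocentres by reagent-controlled allylation and sets out from 2. Asymmetric crotylboration with (Z)-crotyldiisopinocampheylborane of the appropriate antipode (THF, −78 °C; NaBO3·4H2O work-up) should give the syn alcohol (1S,2R)-1-[3,5-dimethoxy-4-(tosyloxy)phenyl]-2-methylbut-3-en-1-ol F1. Hydroboration with 9-borabicyclo[3.3.1]nonane and oxidation with NaBO3·4H2O should give (1S,2R)-1-[3,5-dimethoxy-4-(tosyloxy)phenyl]-2-methylbutane-1,4-diol F2. Oxidation with catalytic (2,2,6,6-tetramethylpiperidin-1-yl)oxyl and PhI(OAc)2 in CH2Cl2 takes the primary alcohol through the lactol to the lactone, and the route is rejoined at 4.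

**Step 4.** Poor facial selectivity, slow turnover on a hindered conjugated alkene, or migration of the double bond into the ring could spoil the C3 centre. The fallback sets C3 by enolate chemistry and sets out from 4. LiN(iPr)2 and MeI at −78 °C should methylate anti to the C4 methyl group and give (3R,4R,5S)-5-[3,5-dimethoxy-4-(tosyloxy)phenyl]-3,4-dimethyloxolan-2-one F3. A second deprotonation with LiN(iPr)2 and kinetic protonation by 2,6-di-tert-butyl-4-methylphenol at −78 °C should deliver the proton to the open face and push the methyl group cis, rejoining the route at 8.

**Step 6.** The arene is only moderately nucleophilic, so the oxocarbenium ion may instead lose a proton reversibly to the cyclic enol ether, which would scramble C3; the product may also be alkylated a second time. The fallback uses an organometallic nucleophile on an anomeric sulfone and sets out from 9. Benzenesulfinic acid with CaCl2 in CH2Cl2 should give (3S,4R,5S)-5-[3,5-dimethoxy-4-(tosyloxy)phenyl]-3,4-dimethyl-2-(phenylsulfonyl)oxolane F4. 3,4-Dimethoxyphenylmagnesium bromide with ZnBr2 in THF then displaces the sulfinate through the same oxocarbenium ion, now captured quickly by an arylzinc species, and the route is rejoined at 11.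

**Step 8.** The benzylic cation at C5 may be captured irreversibly by the 3,4-dimethoxyphenyl ring (Friedel–Crafts closure to an aryltetralin) or may oligomerize as a quinone methide before the ring re-closes; the equilibration may also stop short. The fallback inverts C5 by substitution before the second aryl ring is present and sets out from 8.
- LiOH in THF–H2O and careful acidification at 0 °C give (2S,3R,4S)-4-[3,5-dimethoxy-4-(tosyloxy)phenyl]-4-hydroxy-2,3-dimethylbutanoic acid F5, which is used at once.
- Mitsunobu lactonization (PPh3, diisopropyl azodicarboxylate, THF, 0 °C) should close the ring with inversion at the benzylic carbon to (3S,4R,5R)-5-[3,5-dimethoxy-4-(tosyloxy)phenyl]-3,4-dimethyloxolan-2-one F6.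
- iBu2AlH at −78 °C gives the lactol (3S,4R,5R)-5-[3,5-dimethoxy-4-(tosyloxy)phenyl]-3,4-dimethyloxolan-2-ol F7.
- BF3·OEt2 with 10 should add the arene trans to the C3 methyl group and give (2S,3S,4R,5R)-2-(3,4-dimethoxyphenyl)-5-[3,5-dimethoxy-4-(tosyloxy)phenyl]-3,4-dimethyloxolane F8.
- KOH in EtOH–H2O then removes the sulfonate, and the route is rejoined at 13.

## Further compounds

F1 | step 2 | (1S,2R)-1-[3,5-dimethoxy-4-(tosyloxy)phenyl]-2-methylbut-3-en-1-ol | Cc1ccc(cc1)S(=O)(=O)Oc1c(OC)cc(cc1OC)[C@@H](O)[C@H](C)C=C
F2 | step 2 | (1S,2R)-1-[3,5-dimethoxy-4-(tosyloxy)phenyl]-2-methylbutane-1,4-diol | Cc1ccc(cc1)S(=O)(=O)Oc1c(OC)cc(cc1OC)[C@@H](O)[C@H](C)CCO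
F3 | step 4 | (3R,4R,5S)-5-[3,5-dimethoxy-4-(tosyloxy)phenyl]-3,4-dimethyloxolan-2-one | Cc1ccc(cc1)S(=O)(=O)Oc1c(OC)cc(cc1OC)[C@H]1OC(=O)[C@H](C)[C@H]1C
F4 | step 6 | (3S,4R,5S)-5-[3,5-dimethoxy-4-(tosyloxy)phenyl]-3,4-dimethyl-2-(phenylsulfonyl)oxolane (C2 anomers) | Cc1ccc(cc1)S(=O)(=O)Oc1c(OC)cc(cc1OC)[C@H]1OC(S(=O)(=O)c2ccccc2)[C@@H](C)[C@H]1C
F5 | step 8 | (2S,3R,4S)-4-[3,5-dimethoxy-4-(tosyloxy)phenyl]-4-hydroxy-2,3-dimethylbutanoic acid | Cc1ccc(cc1)S(=O)(=O)Oc1c(OC)cc(cc1OC)[C@@H](O)[C@H](C)[C@H](C)C(O)=O
F6 | step 8 | (3S,4R,5R)-5-[3,5-dimethoxy-4-(tosyloxy)phenyl]-3,4-dimethyloxolan-2-one | Cc1ccc(cc1)S(=O)(=O)Oc1c(OC)cc(cc1OC)[C@@H]1OC(=O)[C@@H](C)[C@H]1C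
F7 | step 8 | (3S,4R,5R)-5-[3,5-dimethoxy-4-(tosyloxy)phenyl]-3,4-dimethyloxolan-2-ol (C2 anomers) | Cc1ccc(cc1)S(=O)(=O)Oc1c(OC)cc(cc1OC)[C@@H]1OC(O)[C@@H](C)[C@H]1C
F8 | step 8 | (2S,3S,4R,5R)-2-(3,4-dimethoxyphenyl)-5-[3,5-dimethoxy-4-(tosyloxy)phenyl]-3,4-dimethyloxolane | COc1ccc([C@H]2O[C@@H](c3cc(OC)c(OS(=O)(=O)c4ccc(C)cc4)c(OC)c3)[C@H](C)[C@@H]2C)cc1OC
A1 | alternative 1 | furan | c1ccoc1
A2 | alternative 1 | maleic anhydride | O=C1OC(=O)C=C1
A3 | alternative 1 | exo-7-oxabicyclo[2.2.1]hept-5-ene-2,3-dicarboxylic anhydride (meso) | C1=C[C@H]2O[C@@H]1[C@H](C(=O)O3)[C@@H]2C3=O
A4 | alternative 1 | meso-3,4-dimethyloxolane-2,5-dicarboxylic acid (carboxyl groups cis to each other and trans to the cis methyl groups) | OC(=O)[C@H]1O[C@@H](C(O)=O)[C@H](C)[C@@H]1C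
A5 | alternative 2 | 1-(4-benzyloxy-3,5-dimethoxyphenyl)-2-bromopropyl 1-(3,4-dimethoxyphenyl)prop-2-enyl ether (oxygen-bearing carbons configured as in the target, bromide carbon undefined) | COc1ccc(cc1OC)[C@H](C=C)O[C@@H](c1cc(OC)c(OCc2ccccc2)c(OC)c1)C(C)Br
A6 | alternative 2 | (2S,3S,4R,5R)-5-(4-benzyloxy-3,5-dimethoxyphenyl)-2-(3,4-dimethoxyphenyl)-3,4-dimethyloxolane (O-benzyl ether of the target) | COc1ccc([C@H]2O[C@@H](c3cc(OC)c(OCc4ccccc4)c(OC)c3)[C@H](C)[C@@H]2C)cc1OC
A7 | alternative 3 | (1Z,3S,4S)-4-(3,4-dimethoxyphenyl)-4-hydroxy-3-methylbut-1-en-1-yl N,N-diisopropylcarbamate | COc1ccc(cc1OC)[C@@H](O)[C@@H](C)/C=C\OC(=O)N(C(C)C)C(C)C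
A8 | alternative 3 | 4-benzyloxy-3,5-dimethoxybenzaldehyde | COc1cc(C=O)cc(OC)c1OCc1ccccc1
A9 | alternative 3 | 2-(4-benzyloxy-3,5-dimethoxyphenyl)-5-(3,4-dimethoxyphenyl)-4-methyloxolane-3-carbaldehyde (ring configured as in the target) | COc1ccc([C@H]2O[C@@H](c3cc(OC)c(OCc4ccccc4)c(OC)c3)[C@H](C=O)[C@@H]2C)cc1OC
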